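The target is cut at two bonds: ring-fusion CH to the oxygenated ring-fusion carbon of the cycloheptanone (ring B), and CH2 to carbinol CH of the cyclopentane (ring A). The array exploited is C(=O)–CH(fusion)–C(O)(fusion) of ring B, with the CH2–CH(O)–CMe2 arm of ring A returning to the oxygenated fusion carbon. A pinacol-terminated Prins cyclisation closes ring A, enlarges a cyclohexane to ring B and unveils the ketone in one operation. Its precursor is a cis-1,2-bis(trimethylsilyloxy)-1-vinylcyclohexane with a dibenzyl acetal arm cis to the vinyl group, a vicinal methyl pair and a benzyloxypropyl chain.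

Key step: step 15

Assumption: in step 1 the (R,S,S)-phosphoramidite gives the (R)-methyl centre (mirror image of the usual (S,R,R)-ligand/(S)-3-alkylcyclohexanone pairing); if the sense were opposite, the antipodal ligand would be taken.

Correction: in the chair-like Prins array the benzyloxy group is expected equatorial, which places it cis to the tertiary silyloxy group, not anti. The key-step product is therefore written as the (2R) carbinol ether, and the carbinol is re-set by oxidation (step 17) and hydroxyl-directed reduction (step 21), so either epimer is usable.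

Step 1
Reactants: 1 cyclohex-2-en-1-one; 2 prop-2-en-1-yl acetate (allyl acetate)
Product: 4 (2S,3R)-3-methyl-2-(prop-2-en-1-yl)cyclohexan-1-one, via zinc enolate 3 (not isolated)
Conditions: Me2Zn, Cu(OTf)2 (cat.), (R,S,S)-O,O'-(1,1'-binaphthyl-2,2'-diyl) N,N-bis(1-phenylethyl)phosphoramidite (cat.), toluene, −30 °C; then 2, Pd(PPh3)4 (cat.), 0 °C
Reagents that add atoms: dimethylzinc, C[Zn]C
Why: Copper-catalysed asymmetric conjugate addition sets the methyl-bearing centre (R) by ligand control, and the zinc enolate is allylated anti to that methyl group (trans, 2S) by Tsuji–Trost allylation.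

Step 2
Reactants: 4 (2S,3R)-3-methyl-2-(prop-2-en-1-yl)cyclohexan-1-one
Product: 5 (2S,3R,6E)-6-[(dimethylamino)methylidene]-3-methyl-2-(prop-2-en-1-yl)cyclohexan-1-one
Conditions: t-BuOCH(NMe2)2, toluene, 80 °C
Reagents that add atoms: tert-butoxybis(dimethylamino)methane, CC(C)(C)OC(N(C)C)N(C)C
Why: Aminomethylenation can occur only at the α-methylene group, which blocks that side and installs the carbon that is later cleaved off to leave the second carbonyl (enaminone formation).

Step 3
Reactants: 5 (2S,3R,6E)-6-[(dimethylamino)methylidene]-3-methyl-2-(prop-2-en-1-yl)cyclohexan-1-one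
Product: 7 (2R,3R,6E)-6-[(dimethylamino)methylidene]-2,3-dimethyl-2-(prop-2-en-1-yl)cyclohexan-1-one, via potassium enolate 6 (not isolated)
Conditions: KN(SiMe3)2, THF, −78 °C; MeI, −78 to 0 °C
Reagents that add atoms: iodomethane, CI
Why: Only the C-2 proton is left for enolisation, and in the enolate the C-3 methyl is pseudoaxial to escape A(1,2) strain with the allyl group, so iodomethane enters on the opposite face and the new methyl is trans to the old one (2R); enolate alkylation of a blocked ketone.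

Step 4
Reactants: 7 (2R,3R,6E)-6-[(dimethylamino)methylidene]-2,3-dimethyl-2-(prop-2-en-1-yl)cyclohexan-1-one
Product: 9 (2R,3R,6E)-6-[(dimethylamino)methylidene]-2-(3-hydroxypropyl)-2,3-dimethylcyclohexan-1-one, via alkylborane 8 (not isolated)
Conditions: 9-BBN, THF, 0 °C to rt; then NaBO3·4H2O, H2O, rt
Reagents that add atoms: sodium perborate, [Na+].[O-]OB=O
Why: 9-BBN adds anti-Markovnikov to the terminal alkene and leaves the vinylogous amide alone (hydroboration–oxidation); no stereocentre is formed.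

Step 5
Reactants: 9 (2R,3R,6E)-6-[(dimethylamino)methylidene]-2-(3-hydroxypropyl)-2,3-dimethylcyclohexan-1-one
Product: 10 (2R,3R,6E)-2-[3-(benzyloxy)propyl]-6-[(dimethylamino)methylidene]-2,3-dimethylcyclohexan-1-one
Conditions: NaH, BnBr, Bu4NI (cat.), THF, 0 °C to rt
Reagents that add atoms: benzyl bromide, BrCc1ccccc1
Why: Williamson ether synthesis on the primary alkoxide; the ketone has no α-hydrogen left, so the base has nothing else to attack.

Step 6
Reactants: 10 (2R,3R,6E)-2-[3-(benzyloxy)propyl]-6-[(dimethylamino)methylidene]-2,3-dimethylcyclohexan-1-one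
Product: 11 (3R,4R)-3-[3-(benzyloxy)propyl]-3,4-dimethylcyclohexane-1,2-dione
Conditions: O2, hν, meso-tetraphenylporphyrin (cat.), CH2Cl2, −78 °C
Reagents that add atoms: dioxygen, O=O
Why: Singlet oxygen adds to the electron-rich enaminone double bond and the dioxetane cleaves to the 1,2-dione and dimethylformamide ([2+2] photooxygenation and cleavage of an enaminone).

Step 7
Reactants: 11 (3R,4R)-3-[3-(benzyloxy)propyl]-3,4-dimethylcyclohexane-1,2-dione; 12 1-bromo-3-methylbut-2-ene
Product: 13 (5R,6R)-6-[3-(benzyloxy)propyl]-2-hydroxy-5,6-dimethyl-2-(2-methylbut-3-en-2-yl)cyclohexan-1-one (both C-2 epimers)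
Conditions: In powder, THF–H2O, rt
Reagents that add atoms: none
Why: Barbier allylation: the prenylindium species adds through its γ-carbon to the carbonyl remote from the quaternary carbon and so builds the CMe2 arm; the configuration of the new carbinol is irrelevant because step 8 planarises it.

Step 8
Reactants: 13 (5R,6R)-6-[3-(benzyloxy)propyl]-2-hydroxy-5,6-dimethyl-2-(2-methylbut-3-en-2-yl)cyclohexan-1-one (both C-2 epimers)
Product: 14 (5R,6R)-6-[3-(benzyloxy)propyl]-5,6-dimethyl-2-(2-methylbut-3-en-2-yl)cyclohex-2-en-1-one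
Conditions: methyl N-(triethylammoniosulfonyl)carbamate (inner salt), toluene, 80 °C
Reagents that add atoms: none
Why: The sulfamate of the tertiary alcohol undergoes syn elimination with the only β-hydrogens present, those of the ring CH2, so both epimers converge on one conjugated enone (dehydration by Ei elimination).

Step 9
Reactants: 14 (5R,6R)-6-[3-(benzyloxy)propyl]-5,6-dimethyl-2-(2-methylbut-3-en-2-yl)cyclohex-2-en-1-one
Product: 15 2-{(4R,5R)-5-[3-(benzyloxy)propyl]-4,5-dimethyl-6-oxocyclohex-1-en-1-yl}-2-methylpropanal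
Conditions: OsO4 (cat.), NaIO4, 2,6-lutidine, dioxane–H2O, rt
Reagents that add atoms: sodium periodate, [Na+].[O-]I(=O)(=O)=O
Why: Lemieux–Johnson oxidation: OsO4 takes the monosubstituted vinyl group far faster than the hindered, electron-poor enone double bond, and periodate cleaves the diol to the aldehyde.

Step 10
Reactants: 15 2-{(4R,5R)-5-[3-(benzyloxy)propyl]-4,5-dimethyl-6-oxocyclohex-1-en-1-yl}-2-methylpropanal
Product: 16 (5R,6R)-6-[3-(benzyloxy)propyl]-2-[1,1-bis(benzyloxy)-2-methylpropan-2-yl]-5,6-dimethylcyclohex-2-en-1-one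
Conditions: BnOSiMe3, Me3SiOTf (cat.), CH2Cl2, −78 °C
Reagents that add atoms: benzyloxytrimethylsilane, C[Si](C)(C)OCc1ccccc1
Why: Silyl triflate-catalysed acetalisation with the alkoxysilane, driven by formation of the disiloxane, converts the aldehyde at low temperature and leaves the hindered enone carbonyl.

Step 11
Reactants: 16 (5R,6R)-6-[3-(benzyloxy)propyl]-2-[1,1-bis(benzyloxy)-2-methylpropan-2-yl]-5,6-dimethylcyclohex-2-en-1-one; 17 ethynylmagnesium bromide
Product: 18 (1R,5R,6R)-6-[3-(benzyloxy)propyl]-2-[1,1-bis(benzyloxy)-2-methylpropan-2-yl]-1-ethynyl-5,6-dimethylcyclohex-2-en-1-ol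
Conditions: CeCl3, THF, −78 to 0 °C
Reagents that add atoms: none
Why: The small organocerium acetylide adds 1,2; the lower face of the carbonyl is screened in either half-chair (by the pseudoaxial chain on C-6 in one, by the axial C-5 methyl in the other) while the upper face is free when the chain is pseudoaxial, so the ethynyl group should enter cis to the C-6 methyl (1R).

Step 12
Reactants: 18 (1R,5R,6R)-6-[3-(benzyloxy)propyl]-2-[1,1-bis(benzyloxy)-2-methylpropan-2-yl]-1-ethynyl-5,6-dimethylcyclohex-2-en-1-ol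
Product: 19 (1S,2R,3R,4R,6S)-3-[3-(benzyloxy)propyl]-1-[1,1-bis(benzyloxy)-2-methylpropan-2-yl]-2-ethynyl-3,4-dimethyl-7-oxabicyclo[4.1.0]heptan-2-ol
Conditions: VO(acac)2 (cat.), t-BuOOH, CH2Cl2, 0 °C to rt
Reagents that add atoms: tert-butyl hydroperoxide, CC(C)(C)OO
Why: Hydroxyl-directed vanadium-catalysed epoxidation: the vanadium alkoxide of the tertiary allylic alcohol delivers oxygen to the ring alkene on the hydroxyl face (epoxide cis to OH, 1S,6S), and the alkyne is inert.

Step 13
Reactants: 19 (1S,2R,3R,4R,6S)-3-[3-(benzyloxy)propyl]-1-[1,1-bis(benzyloxy)-2-methylpropan-2-yl]-2-ethynyl-3,4-dimethyl-7-oxabicyclo[4.1.0]heptan-2-ol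
Product: 20 (1R,2R,3R,4R)-3-[3-(benzyloxy)propyl]-1-[1,1-bis(benzyloxy)-2-methylpropan-2-yl]-2-ethenyl-3,4-dimethylcyclohexane-1,2-diol
Conditions: LiAlH4, THF, 0 to 65 °C
Reagents that add atoms: none
Why: Hydride opens the epoxide at its CH carbon (SN2, trans-diaxial), which leaves the tertiary alcohol with the oxygen configuration fixed in step 12, and the aluminium alkoxide of the propargylic alcohol reduces the alkyne to the vinyl group (trans-hydroalumination).

Step 14
Reactants: 20 (1R,2R,3R,4R)-3-[3-(benzyloxy)propyl]-1-[1,1-bis(benzyloxy)-2-methylpropan-2-yl]-2-ethenyl-3,4-dimethylcyclohexane-1,2-diol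
Product: 21 1,2-bis(trimethylsilyl) ether of 20
Conditions: 1-(trimethylsilyl)imidazole, neat, 70 °C
Reagents that add atoms: 1-(trimethylsilyl)imidazole, C[Si](C)(C)n1ccnc1
Why: This reagent silylates hindered tertiary alcohols without acid, so the acetal is not ionised before the key step (O-silylation).

Step 15
Reactants: 21 1,2-bis(trimethylsilyl) ether of 20
Product: 22 (2R,3aS,5R,6R,8aS)-2-(benzyloxy)-5-[3-(benzyloxy)propyl]-1,1,5,6-tetramethyl-8a-[(trimethylsilyl)oxy]octahydroazulen-4(1H)-one
Conditions: SnCl4, 2,6-di-tert-butyl-4-methylpyridine, CH2Cl2, −78 to −30 °C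
Reagents that add atoms: none
Why: SnCl4 ionises the dibenzyl acetal, the axial vinyl group attacks the benzyloxycarbenium ion through a chair-like six-membered array (endo for the alkene, exo for C=O+), and as charge builds on the internal vinyl carbon the neighbouring silyloxy-bearing ring carbon shifts to it while the carbinol oxygen becomes the ketone and loses its silyl group. This is a Prins–pinacol ring-enlarging cyclopentane annulation of a 1-alkenylcycloalkanol silyl ether with an acetal arm, applied here with an unsubstituted vinyl terminator and an oxygenated migrating carbon. The Prins ring is closed by the 6-endo attack and contracts to the cyclopentane in the 1,2-shift, and the same shift enlarges the cyclohexane to the cycloheptanone. The migrating carbon keeps its configuration and bonds to the cationic carbon within the only chair open to the cis vinyl/arm pair (arm equatorial, vinyl axial), so the ring-fusion hydrogen ends anti to the silyloxy group (3aS, trans fusion); the benzyloxy group takes the equatorial site, because the axial one clashes with the ring CH2 on the migrating carbon, and so ends cis to the silyloxy group (2R). The step needs the oxygenated ring carbon to migrate and not the quaternary one: its bond lies nearly parallel to the developing empty orbital whereas the bond to the quaternary carbon is equatorial on the new ring, and the silyloxy group raises its migratory aptitude.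

Step 16
Reactants: 22 (2R,3aS,5R,6R,8aS)-2-(benzyloxy)-5-[3-(benzyloxy)propyl]-1,1,5,6-tetramethyl-8a-[(trimethylsilyl)oxy]octahydroazulen-4(1H)-one
Product: 23 (2R,3aS,5R,6R,8aS)-2,8a-dihydroxy-5-(3-hydroxypropyl)-1,1,5,6-tetramethyloctahydroazulen-4(1H)-one
Conditions: H2 (1 atm), Pd(OH)2/C, MeOH, HCl (cat.), rt
Reagents that add atoms: none
Why: Catalytic hydrogenolysis removes both benzyl ethers and the acidic methanol cleaves the tertiary trimethylsilyl ether, while the hindered ketone is untouched.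

Step 17
Reactants: 23 (2R,3aS,5R,6R,8aS)-2,8a-dihydroxy-5-(3-hydroxypropyl)-1,1,5,6-tetramethyloctahydroazulen-4(1H)-one
Product: 24 3-[(3aS,5R,6R,8aS)-8a-hydroxy-1,1,5,6-tetramethyl-2,4-dioxodecahydroazulen-5-yl]propanoic acid
Conditions: Pr4N[RuO4] (cat.), NMO·H2O, MeCN, rt
Reagents that add atoms: water, O
Why: Perruthenate oxidation takes the secondary alcohol to the cyclopentanone and, through the aldehyde hydrate, the primary alcohol to the acid, with the tertiary alcohol inert; this erases the carbinol configuration left by step 15.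

Step 18
Reactants: 24 3-[(3aS,5R,6R,8aS)-8a-hydroxy-1,1,5,6-tetramethyl-2,4-dioxodecahydroazulen-5-yl]propanoic acid
Product: 26 (3aS,5R,6R,8aS)-5-(4-diazo-3-oxobutyl)-8a-hydroxy-1,1,5,6-tetramethylhexahydroazulene-2,4(1H,3H)-dione, via mixed anhydride 25 (not isolated)
Conditions: i-BuOCOCl, 4-methylmorpholine, THF, −15 °C; CH2N2, Et2O, 0 °C
Reagents that add atoms: diazomethane, C=[N+]=[N-]
Why: The acid is activated as the mixed carbonic anhydride, which the hindered tertiary alcohol does not attack, and acylation of diazomethane gives the diazoketone (first stage of the Arndt–Eistert sequence).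

Step 19
Reactants: 26 (3aS,5R,6R,8aS)-5-(4-diazo-3-oxobutyl)-8a-hydroxy-1,1,5,6-tetramethylhexahydroazulene-2,4(1H,3H)-dione
Product: 27 (3aS,5R,6R,8aS)-8a-hydroxy-5-(4-hydroxy-3-oxobutyl)-1,1,5,6-tetramethylhexahydroazulene-2,4(1H,3H)-dione
Conditions: aq. HClO4 (0.5 M), THF, rt
Reagents that add atoms: water, O
Why: Protonation of the diazoketone gives a diazonium ion that water displaces with loss of nitrogen (acid hydrolysis of a diazoketone to the hydroxymethyl ketone).

Step 20
Reactants: 27 (3aS,5R,6R,8aS)-8a-hydroxy-5-(4-hydroxy-3-oxobutyl)-1,1,5,6-tetramethylhexahydroazulene-2,4(1H,3H)-dione; 28 (triphenylphosphoranylidene)ketene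
Product: 30 (3aS,5R,6R,8aS)-8a-hydroxy-1,1,5,6-tetramethyl-5-[2-(5-oxo-2,5-dihydrofuran-3-yl)ethyl]hexahydroazulene-2,4(1H,3H)-dione, via ylide ester 29 (not isolated)
Conditions: toluene, 90 °C
Reagents that add atoms: none
Why: The primary hydroxyl adds to the ketene ylide and the resulting acyl-stabilised ylide closes onto the neighbouring ketone by intramolecular Wittig olefination to form the butenolide; the tertiary alcohol and the hindered ring ketones do not react.

Step 21
Reactants: 30 (3aS,5R,6R,8aS)-8a-hydroxy-1,1,5,6-tetramethyl-5-[2-(5-oxo-2,5-dihydrofuran-3-yl)ethyl]hexahydroazulene-2,4(1H,3H)-dione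
Product: 31 (2S,3aS,5R,6R,8aS)-2,8a-dihydroxy-1,1,5,6-tetramethyl-5-[2-(5-oxo-2,5-dihydrofuran-3-yl)ethyl]octahydroazulen-4(1H)-one
Conditions: Me4N[BH(OAc)3], MeCN–AcOH, −30 to 0 °C
Reagents that add atoms: none
Why: Evans–Saksena reduction: the tertiary hydroxyl exchanges onto boron and delivers hydride to the cyclopentanone on its own face, giving the anti 1,3-diol (2S); the butenolide and the ring ketone flanked by a quaternary carbon should be left.

Compound list
1 | cyclohex-2-en-1-one | O=C1C=CCCC1 | starting material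
2 | prop-2-en-1-yl acetate | CC(=O)OCC=C | starting material
3 | methylzinc (R)-3-methylcyclohex-1-en-1-olate | C[C@@H]1CCCC(O[Zn]C)=C1 | intermediate
4 | (2S,3R)-3-methyl-2-(prop-2-en-1-yl)cyclohexan-1-one | C[C@@H]1CCCC(=O)[C@H]1CC=C | intermediate
5 | (2S,3R,6E)-6-[(dimethylamino)methylidene]-3-methyl-2-(prop-2-en-1-yl)cyclohexan-1-one | C[C@@H]1CC/C(=C\N(C)C)C(=O)[C@H]1CC=C | intermediate
6 | potassium (3R,6E)-6-[(dimethylamino)methylidene]-3-methyl-2-(prop-2-en-1-yl)cyclohex-1-en-1-olate | C[C@@H]1CC/C(=C\N(C)C)C(O[K])=C1CC=C | intermediate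
7 | (2R,3R,6E)-6-[(dimethylamino)methylidene]-2,3-dimethyl-2-(prop-2-en-1-yl)cyclohexan-1-one | C[C@@H]1CC/C(=C\N(C)C)C(=O)[C@]1(C)CC=C | intermediate
8 | B-alkyl-9-borabicyclo[3.3.1]nonane from 7 (boron on the terminal chain carbon) | C[C@@H]1CC/C(=C\N(C)C)C(=O)[C@]1(C)CCCB1C2CCCC1CCC2 | intermediate
9 | (2R,3R,6E)-6-[(dimethylamino)methylidene]-2-(3-hydroxypropyl)-2,3-dimethylcyclohexan-1-one | C[C@@H]1CC/C(=C\N(C)C)C(=O)[C@]1(C)CCCO | intermediate
10 | (2R,3R,6E)-2-[3-(benzyloxy)propyl]-6-[(dimethylamino)methylidene]-2,3-dimethylcyclohexan-1-one | C[C@@H]1CC/C(=C\N(C)C)C(=O)[C@]1(C)CCCOCc2ccccc2 | intermediate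
11 | (3R,4R)-3-[3-(benzyloxy)propyl]-3,4-dimethylcyclohexane-1,2-dione | C[C@@H]1CCC(=O)C(=O)[C@]1(C)CCCOCc2ccccc2 | intermediate
12 | 1-bromo-3-methylbut-2-ene | CC(C)=CCBr | starting material
13 | (5R,6R)-6-[3-(benzyloxy)propyl]-2-hydroxy-5,6-dimethyl-2-(2-methylbut-3-en-2-yl)cyclohexan-1-one (both C-2 epimers) | C[C@@H]1CCC(O)(C(C)(C)C=C)C(=O)[C@]1(C)CCCOCc2ccccc2 | intermediate
14 | (5R,6R)-6-[3-(benzyloxy)propyl]-5,6-dimethyl-2-(2-methylbut-3-en-2-yl)cyclohex-2-en-1-one | C[C@@H]1CC=C(C(C)(C)C=C)C(=O)[C@]1(C)CCCOCc2ccccc2 | intermediate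
15 | 2-{(4R,5R)-5-[3-(benzyloxy)propyl]-4,5-dimethyl-6-oxocyclohex-1-en-1-yl}-2-methylpropanal | C[C@@H]1CC=C(C(C)(C)C=O)C(=O)[C@]1(C)CCCOCc2ccccc2 | intermediate
16 | (5R,6R)-6-[3-(benzyloxy)propyl]-2-[1,1-bis(benzyloxy)-2-methylpropan-2-yl]-5,6-dimethylcyclohex-2-en-1-one | C[C@@H]1CC=C(C(C)(C)C(OCc3ccccc3)OCc3ccccc3)C(=O)[C@]1(C)CCCOCc2ccccc2 | intermediate
17 | ethynylmagnesium bromide | C#C[Mg]Br | starting material
18 | (1R,5R,6R)-6-[3-(benzyloxy)propyl]-2-[1,1-bis(benzyloxy)-2-methylpropan-2-yl]-1-ethynyl-5,6-dimethylcyclohex-2-en-1-ol | C[C@@H]1CC=C(C(C)(C)C(OCc3ccccc3)OCc3ccccc3)[C@@](O)(C#C)[C@]1(C)CCCOCc2ccccc2 | intermediate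
19 | (1S,2R,3R,4R,6S)-3-[3-(benzyloxy)propyl]-1-[1,1-bis(benzyloxy)-2-methylpropan-2-yl]-2-ethynyl-3,4-dimethyl-7-oxabicyclo[4.1.0]heptan-2-ol | C[C@@H]1C[C@@H]2O[C@]2(C(C)(C)C(OCc3ccccc3)OCc3ccccc3)[C@@](O)(C#C)[C@]1(C)CCCOCc4ccccc4 | intermediate
20 | (1R,2R,3R,4R)-3-[3-(benzyloxy)propyl]-1-[1,1-bis(benzyloxy)-2-methylpropan-2-yl]-2-ethenyl-3,4-dimethylcyclohexane-1,2-diol | C[C@@H]1CC[C@@](O)(C(C)(C)C(OCc3ccccc3)OCc3ccccc3)[C@@](O)(C=C)[C@]1(C)CCCOCc2ccccc2 | intermediate
21 | 1,2-bis(trimethylsilyl) ether of 20 (key-step precursor) | C[C@@H]1CC[C@@](O[Si](C)(C)C)(C(C)(C)C(OCc3ccccc3)OCc3ccccc3)[C@@](O[Si](C)(C)C)(C=C)[C@]1(C)CCCOCc2ccccc2 | intermediate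
22 | (2R,3aS,5R,6R,8aS)-2-(benzyloxy)-5-[3-(benzyloxy)propyl]-1,1,5,6-tetramethyl-8a-[(trimethylsilyl)oxy]octahydroazulen-4(1H)-one (key-step product) | C[C@@H]1CC[C@]2(O[Si](C)(C)C)[C@H](C[C@@H](OCc3ccccc3)C2(C)C)C(=O)[C@]1(C)CCCOCc4ccccc4 | intermediate
23 | (2R,3aS,5R,6R,8aS)-2,8a-dihydroxy-5-(3-hydroxypropyl)-1,1,5,6-tetramethyloctahydroazulen-4(1H)-one | C[C@@H]1CC[C@]2(O)[C@H](C[C@@H](O)C2(C)C)C(=O)[C@]1(C)CCCO | intermediate
24 | 3-[(3aS,5R,6R,8aS)-8a-hydroxy-1,1,5,6-tetramethyl-2,4-dioxodecahydroazulen-5-yl]propanoic acid | C[C@@H]1CC[C@]2(O)[C@H](CC(=O)C2(C)C)C(=O)[C@]1(C)CCC(=O)O | intermediate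
25 | isobutyl carbonic mixed anhydride of 24 | C[C@@H]1CC[C@]2(O)[C@H](CC(=O)C2(C)C)C(=O)[C@]1(C)CCC(=O)OC(=O)OCC(C)C | intermediate
26 | (3aS,5R,6R,8aS)-5-(4-diazo-3-oxobutyl)-8a-hydroxy-1,1,5,6-tetramethylhexahydroazulene-2,4(1H,3H)-dione | C[C@@H]1CC[C@]2(O)[C@H](CC(=O)C2(C)C)C(=O)[C@]1(C)CCC(=O)C=[N+]=[N-] | intermediate
27 | (3aS,5R,6R,8aS)-8a-hydroxy-5-(4-hydroxy-3-oxobutyl)-1,1,5,6-tetramethylhexahydroazulene-2,4(1H,3H)-dione | C[C@@H]1CC[C@]2(O)[C@H](CC(=O)C2(C)C)C(=O)[C@]1(C)CCC(=O)CO | intermediate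
28 | (triphenylphosphoranylidene)ketene | O=C=C=P(c1ccccc1)(c1ccccc1)c1ccccc1 | starting material
29 | (triphenylphosphoranylidene)acetate ester of the primary hydroxyl of 27 | C[C@@H]1CC[C@]2(O)[C@H](CC(=O)C2(C)C)C(=O)[C@]1(C)CCC(=O)COC(=O)C=P(c3ccccc3)(c3ccccc3)c3ccccc3 | intermediate
30 | (3aS,5R,6R,8aS)-8a-hydroxy-1,1,5,6-tetramethyl-5-[2-(5-oxo-2,5-dihydrofuran-3-yl)ethyl]hexahydroazulene-2,4(1H,3H)-dione | C[C@@H]1CC[C@]2(O)[C@H](CC(=O)C2(C)C)C(=O)[C@]1(C)CCC1=CC(=O)OC1 | intermediate
31 | (2S,3aS,5R,6R,8aS)-2,8a-dihydroxy-1,1,5,6-tetramethyl-5-[2-(5-oxo-2,5-dihydrofuran-3-yl)ethyl]octahydroazulen-4(1H)-one (CNP0077405.3) | C[C@@H]1CC[C@]2(O)[C@H](C[C@H](O)C2(C)C)C(=O)[C@]1(C)CCC1=CC(=O)OC1 | target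

Total steps: 21. Longest linear sequence: 21 steps (1 to 31).

Steps most likely to fail

1. Step 15. The ionised acetal may fragment (cleavage of the bond between the two fully substituted carbons, pushed by the silyloxy group), or the silyl groups may be lost before the weakly nucleophilic vinyl group engages. Fallback: ring enlargement and ring closure are separated and no oxocarbenium ion is generated. It sets out from 21. N-Bromosuccinimide (CH2Cl2, −40 °C) forms a bromonium ion on the vinyl group, and the silyloxy-assisted shift of the same ring carbon gives the 2-(bromomethyl)cycloheptanone F1 (halonium-induced semipinacol rearrangement). Pyridinium tosylate in acetone–water unmasks the aldehyde F2. Bu3SnH with azobisisobutyronitrile closes the cyclopentane by 5-exo attack of the primary radical on the aldehyde to give F3. Hydrogenolysis as in step 16 gives the triol F4 (23 with its epimers at C-2 and C-3a), and the oxidation of step 17 comes back at 24; the ring-fusion CH, no longer set by the tether, would be separated or equilibrated at that stage.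

2. Step 12 (with the facial relay of step 11). Oxygen transfer to the very hindered ring alkene may be slow, or the addition in step 11 may not be face-selective, so that the carbinol configuration is not relayed.

3. Step 21. Hydride may also be delivered to the ring ketone, or the hindered tertiary hydroxyl may not bind boron, with loss of chemo- or facial selectivity. Fallback: enzyme control in place of substrate direction. It sets out from 30: a ketoreductase screened for the anti alcohol (NADPH recycled with glucose and glucose dehydrogenase) reduces the unhindered cyclopentanone and comes back at 31.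

Further compounds
F1 | step 15 | (3S,6R,7R)-7-[3-(benzyloxy)propyl]-3-[1,1-bis(benzyloxy)-2-methylpropan-2-yl]-2-(bromomethyl)-6,7-dimethyl-3-[(trimethylsilyl)oxy]cycloheptan-1-one (both C-2 epimers) | C[C@@H]1CC[C@@](O[Si](C)(C)C)(C(C)(C)C(OCc2ccccc2)OCc2ccccc2)C(CBr)C(=O)[C@]1(C)CCCOCc2ccccc2
F2 | step 15 | 2-[(1S,4R,5R)-4-[3-(benzyloxy)propyl]-2-(bromomethyl)-1-hydroxy-4,5-dimethyl-3-oxocycloheptyl]-2-methylpropanal (both C-2 epimers) | C[C@@H]1CC[C@@](O)(C(C)(C)C=O)C(CBr)C(=O)[C@]1(C)CCCOCc2ccccc2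
F3 | step 15 | (5R,6R,8aS)-5-[3-(benzyloxy)propyl]-2,8a-dihydroxy-1,1,5,6-tetramethyloctahydroazulen-4(1H)-one (epimers at C-2 and C-3a) | C[C@@H]1CC[C@]2(O)C(CC(O)C2(C)C)C(=O)[C@]1(C)CCCOCc3ccccc3
F4 | step 15 | (5R,6R,8aS)-2,8a-dihydroxy-5-(3-hydroxypropyl)-1,1,5,6-tetramethyloctahydroazulen-4(1H)-one (23 with its epimers at C-2 and C-3a) | C[C@@H]1CC[C@]2(O)C(CC(O)C2(C)C)C(=O)[C@]1(C)CCCO
F0 | step 21 | none | none
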